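The route rests on opening ring C at C2. This carbon is at the carbonyl oxidation level and lies between C1' of ring B and C3, a former acetyl methyl carbon, so it can enter as carbon monoxide. One palladium-catalysed three-component coupling of a ring A methyl ketone, CO and a ring B aryl bromide forms C1'–C2 and C2–C3 and delivers the open 1,3-diketone. The ketone has one free phenol (future O1) and MOM ethers on the future 5-, 6- and 7-oxygens; ring B is benzylated. Ring C is then closed through the only free phenol before the acetals are cleaved. The chelated 5-OH escapes sulfation, and hydrogenolysis finishes the route.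

Key step: step 6

Assumption: the sulfate half-esters 14 and 15 are drawn and counted as neutral hydrogen sulfates, as in the target SMILES. In the flask they are kept as sodium salts, and the acid form is released only at the very end by cold proton exchange.

Step 1
Reactants: 1 3,4,5-trihydroxybenzaldehyde
Product: 2 3,4,5-tris(methoxymethoxy)benzaldehyde
Conditions: MOMCl (4.5 equiv), i-Pr2NEt (6 equiv), DMF, 0 °C → rt, argon
Reagents that add atoms: chloromethyl methyl ether (MOMCl), COCCl
Why: Williamson-type O-alkylation of the three phenols with the reactive α-chloro ether under amine base is routine for gallic-type aldehydes, and the excess reagent should carry the hindered central 4-OH to completion.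

Step 2
Reactants: 2 3,4,5-tris(methoxymethoxy)benzaldehyde
Product: 3 2-bromo-3,4,5-tris(methoxymethoxy)benzaldehyde
Conditions: NBS (1.05 equiv), MeCN, 0 °C → rt, dark
Reagents that add atoms: N-bromosuccinimide, O=C1CCC(=O)N1Br
Why: Electrophilic aromatic bromination: C2 and C6 are equivalent and each is activated by an ortho and a para acetal oxygen, the formyl group and the first bromine brake a second substitution, and NBS liberates no acid that could touch the MOM groups.

Step 3
Reactants: 3 2-bromo-3,4,5-tris(methoxymethoxy)benzaldehyde
Product: 5 2-bromo-3,4,5-tris(methoxymethoxy)phenol, via aryl formate 4 (not isolated)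
Conditions: mCPBA (1.5 equiv), CH2Cl2, 0 °C → rt; aq Na2S2O3/NaHCO3 wash; crude 4, K2CO3 (0.2 equiv), MeOH, rt
Reagents that add atoms: 3-chloroperbenzoic acid (mCPBA), O=C(OO)c1cccc(Cl)c1
Why: Baeyer–Villiger oxidation, in which the electron-rich aryl group (para acetal oxygen) migrates in preference to hydride, followed by base-catalysed methanolysis of the formate, should turn CHO into OH directly next to the bromine-bearing carbon.

Step 4
Reactants: 5 2-bromo-3,4,5-tris(methoxymethoxy)phenol
Product: 7 1-[2-hydroxy-4,5,6-tris(methoxymethoxy)phenyl]ethanone, via aryllithium phenoxide 6 (not isolated)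
Conditions: n-BuLi (2.2 equiv), THF, −78 °C; MeC(O)N(OMe)Me (1.5 equiv), −78 → 0 °C; aq NH4Cl
Reagents that add atoms: N-methoxy-N-methylacetamide, CC(=O)N(C)OC
Why: The first equivalent of n-BuLi deprotonates the phenol and the second effects bromine–lithium exchange at the site fixed in step 2, the aryllithium being held by the neighbouring MOM oxygen, and the Weinreb ketone synthesis stops at the ketone because the chelated tetrahedral adduct survives until the quench.

Step 5
Reactants: 8 4-bromocatechol
Product: 9 4-bromo-1,2-bis(benzyloxy)benzene
Conditions: BnBr (2.3 equiv), K2CO3 (3 equiv), DMF, 60 °C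
Reagents that add atoms: benzyl bromide, BrCc1ccccc1
Why: Double Williamson ether synthesis of a catechol with benzyl bromide and carbonate base, which leaves the aryl bromide untouched.

Step 6
Reactants: 7 1-[2-hydroxy-4,5,6-tris(methoxymethoxy)phenyl]ethanone, 9 4-bromo-1,2-bis(benzyloxy)benzene (1.3 equiv), 10 carbon monoxide
Product: 11 1-[3,4-bis(benzyloxy)phenyl]-3-[2-hydroxy-4,5,6-tris(methoxymethoxy)phenyl]propane-1,3-dione
Conditions: NaN(SiMe3)2 (2.0 equiv at the start, 1.2 equiv by syringe pump), Pd(dba)2 (5 mol %), Xantphos (6 mol %), CO (1 atm), dioxane, 80 °C; aq NH4Cl, 0 °C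
Reagents that add atoms: none
Why: Xantphos-ligated zerovalent palladium inserts into the C–Br bond of 9, CO migrates into the aryl–palladium bond to give an aroylpalladium bromide (divalent palladium), the sodium enolate of 7 replaces bromide, and reductive elimination forms C2–C3 after C1'–C2 and frees the catalyst. The closest known reaction type is the palladium-catalysed carbonylative α-arylation of aryl methyl ketones with aryl bromides to 1,3-diketones, which has also been used on 2-hydroxyacetophenones. No ring is closed and no stereocentre is created, since 11 is stored in the basic medium as its unreactive diketonate. The step needs aroylation at the methyl carbon and not at the phenoxide oxygen, and the substrate secures this itself: an ester formed at that oxygen lies ortho to the enolate and is carried to carbon by a Baker–Venkataraman acyl shift, so both channels converge on 11. It also needs CO insertion to outrun direct arylation, which the wide bite angle of Xantphos, the low but constant CO pressure and the slow attack of the 2,6-disubstituted aryl ketone enolate favour. The last portion of base is fed slowly because it only has to take up the acidic proton of 11 as it forms, so that free silylamide never builds up beside CO and the aroylpalladium, and MOM acetals and benzyl ethers are inert throughout.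

Step 7
Reactants: 11 1-[3,4-bis(benzyloxy)phenyl]-3-[2-hydroxy-4,5,6-tris(methoxymethoxy)phenyl]propane-1,3-dione
Product: 13 2-[3,4-bis(benzyloxy)phenyl]-5,6,7-trihydroxy-4H-chromen-4-one, via tris-MOM flavone 12 (not isolated)
Conditions: NaOAc (2 equiv), AcOH, 100 °C, until 11 is consumed; then 50 °C, MeOH, conc. HCl; H2O, filtration
Reagents that add atoms: none
Why: Acid-catalysed cyclodehydration of an o-hydroxyaryl 1,3-diketone (the closing stage of a Baker–Venkataraman flavone synthesis) is run first in buffered acetic acid, too weak to cleave aryl MOM acetals at a competitive rate, so that only the free phenol oxygen can become O1 and the 5,7,8-oxygenated isomer that closure through a liberated second ortho oxygen would give is excluded, and only then does HCl–MeOH remove the three acetals by transacetalisation while the benzyl ethers persist.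

Step 8
Reactants: 13 2-[3,4-bis(benzyloxy)phenyl]-5,6,7-trihydroxy-4H-chromen-4-one
Product: 14 2-[3,4-bis(benzyloxy)phenyl]-5-hydroxy-4-oxo-4H-chromene-6,7-diyl bis(hydrogen sulfate)
Conditions: SO3·pyridine (8 equiv), pyridine, argon, rt → 40 °C; aq NaHCO3 to pH 8; C18 silica
Reagents that add atoms: sulfur trioxide–pyridine complex, [O-]S(=O)(=O)[n+]1ccccc1
Why: O-sulfation of phenols with a sulfur trioxide–amine complex: the 6- and 7-hydroxyls react, whereas the 5-hydroxyl is tied to the C4 carbonyl by a six-membered hydrogen bond and is flanked on both sides, which makes it the least reactive flavone position toward sulfating agents, and ring B is masked.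

Step 9
Reactants: 14 2-[3,4-bis(benzyloxy)phenyl]-5-hydroxy-4-oxo-4H-chromene-6,7-diyl bis(hydrogen sulfate)
Product: 15 6-hydroxyluteolin 6,7-disulfate, 2-(3,4-dihydroxyphenyl)-5-hydroxy-4-oxo-4H-chromene-6,7-diyl bis(hydrogen sulfate)
Conditions: H2 (1 atm), Pd/C (10 wt % Pd), MeOH–H2O, rt; filtration; strongly acidic cation-exchange resin (H+ form), H2O, 0–5 °C; freeze-drying
Reagents that add atoms: none
Why: Catalytic hydrogenolysis of aryl benzyl ethers over Pd/C in a neutral medium should touch neither the aryl sulfate anions nor, at one atmosphere and with uptake control, the vinylogous-ester C2–C3 double bond, and a short cold pass over acid resin gives the protonated form.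

Compound list
1 | 3,4,5-trihydroxybenzaldehyde | O=Cc1cc(O)c(O)c(O)c1 | starting material
2 | 3,4,5-tris(methoxymethoxy)benzaldehyde | O=Cc1cc(OCOC)c(OCOC)c(OCOC)c1 | intermediate
3 | 2-bromo-3,4,5-tris(methoxymethoxy)benzaldehyde | O=Cc1cc(OCOC)c(OCOC)c(OCOC)c1Br | intermediate
4 | 2-bromo-3,4,5-tris(methoxymethoxy)phenyl formate (not isolated) | O=COc1cc(OCOC)c(OCOC)c(OCOC)c1Br | intermediate
5 | 2-bromo-3,4,5-tris(methoxymethoxy)phenol | Oc1cc(OCOC)c(OCOC)c(OCOC)c1Br | intermediate
6 | lithium 2-lithio-3,4,5-tris(methoxymethoxy)phenoxide (not isolated) | [Li]Oc1cc(OCOC)c(OCOC)c(OCOC)c1[Li] | intermediate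
7 | 1-[2-hydroxy-4,5,6-tris(methoxymethoxy)phenyl]ethanone | CC(=O)c1c(O)cc(OCOC)c(OCOC)c1OCOC | intermediate
8 | 4-bromocatechol | Oc1ccc(Br)cc1O | starting material
9 | 4-bromo-1,2-bis(benzyloxy)benzene | Brc1ccc(OCc2ccccc2)c(OCc2ccccc2)c1 | intermediate
10 | carbon monoxide | [C-]#[O+] | starting material
11 | 1-[3,4-bis(benzyloxy)phenyl]-3-[2-hydroxy-4,5,6-tris(methoxymethoxy)phenyl]propane-1,3-dione | O=C(CC(=O)c1ccc(OCc2ccccc2)c(OCc2ccccc2)c1)c1c(O)cc(OCOC)c(OCOC)c1OCOC | intermediate
12 | 2-[3,4-bis(benzyloxy)phenyl]-5,6,7-tris(methoxymethoxy)-4H-chromen-4-one (not isolated) | O=c1cc(-c2ccc(OCc3ccccc3)c(OCc3ccccc3)c2)oc2cc(OCOC)c(OCOC)c(OCOC)c12 | intermediate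
13 | 2-[3,4-bis(benzyloxy)phenyl]-5,6,7-trihydroxy-4H-chromen-4-one | O=c1cc(-c2ccc(OCc3ccccc3)c(OCc3ccccc3)c2)oc2cc(O)c(O)c(O)c12 | intermediate
14 | 2-[3,4-bis(benzyloxy)phenyl]-5-hydroxy-4-oxo-4H-chromene-6,7-diyl bis(hydrogen sulfate) | O=c1cc(-c2ccc(OCc3ccccc3)c(OCc3ccccc3)c2)oc2cc(OS(=O)(=O)O)c(OS(=O)(=O)O)c(O)c12 | intermediate
15 | 6-hydroxyluteolin 6,7-disulfate | O=c1cc(-c2ccc(O)c(O)c2)oc2cc(OS(=O)(=O)O)c(OS(=O)(=O)O)c(O)c12 | target

Total step count: 9. Longest linear sequence: 8 steps (1, 2, 3, 4, 6, 7, 8, 9).

Steps most likely to fail

Step 6.
- What may go wrong: oxidative addition of the electron-rich bromide may stall under CO. CO-free α-arylation or capture of the aroylpalladium by the silylamide may compete. The doubly deprotonated ketone may be poorly soluble.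
- Fallback: the C2 carbon is brought in at the acid oxidation level and catalysis is dropped.
- Commercial 3,4-bis(benzyloxy)benzoic acid F1 is turned with (COCl)2 and catalytic DMF in CH2Cl2 into 3,4-bis(benzyloxy)benzoyl chloride F2.
- Ketone 7 is deprotonated with LiN(SiMe3)2 (3.5 equiv, THF, −78 °C) and aroylated with F2 while warming to room temperature. Any O-aroylation is corrected by the Baker–Venkataraman shift under the excess base.
- The detour sets out from 7 and comes back at 11.

Step 8.
- What may go wrong: the second sulfation next to the first anionic sulfate may remain incomplete. The chelated hydroxyl may be partly sulfated. The pyrogallol-type ring A may oxidise in pyridine. Separation of the polar salts may be poor.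
- Fallback: the sulfates are introduced as neutral, chromatographable diesters.
- Triol 13 is treated with 2,2,2-trichloroethyl chlorosulfate, Et3N and DMAP in THF (0 °C → rt). This should give 2-[3,4-bis(benzyloxy)phenyl]-5-hydroxy-4-oxo-4H-chromene-6,7-diyl bis(2,2,2-trichloroethyl) bis(sulfate) F3, which is purified on silica.
- Pd/C with HCO2NH4 in MeOH then removes both trichloroethyl groups by reductive fragmentation and both benzyl groups by transfer hydrogenolysis. The same cold acid-resin pass follows.
- The detour sets out from 13 and comes back at 15, so step 9 is no longer needed.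

Step 7.
- What may go wrong: the MOM group beside the ketone may be lost before ring closure, which opens closure through the wrong oxygen. Closure may also be incomplete before the strong acid is added.
- Fallback: ring C is closed in base, where acetal cleavage is mechanistically impossible, and the sequence is no longer telescoped.
- Diketone 11 is heated with DBU in pyridine at 100–110 °C. The phenoxide adds to the ring B ketone, and E1cB loss of hydroxide from the resulting 2-hydroxyflavanone follows, as in one-pot DBU flavone syntheses.
- Flavone 12 is isolated and freed from any unclosed 11 by chromatography. It is then treated separately with HCl in MeOH at 50 °C.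
- The detour sets out from 11 and comes back at 13. It makes no compound outside the list.

Further compounds
F1 | step 6 | 3,4-bis(benzyloxy)benzoic acid | O=C(O)c1ccc(OCc2ccccc2)c(OCc2ccccc2)c1
F2 | step 6 | 3,4-bis(benzyloxy)benzoyl chloride | O=C(Cl)c1ccc(OCc2ccccc2)c(OCc2ccccc2)c1
F3 | step 8 | 2-[3,4-bis(benzyloxy)phenyl]-5-hydroxy-4-oxo-4H-chromene-6,7-diyl bis(2,2,2-trichloroethyl) bis(sulfate) | O=c1cc(-c2ccc(OCc3ccccc3)c(OCc3ccccc3)c2)oc2cc(OS(=O)(=O)OCC(Cl)(Cl)Cl)c(OS(=O)(=O)OCC(Cl)(Cl)Cl)c(O)c12
F0 | step 7 | none | none
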